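**Retrosynthetic overview**

- The strategy rests on the peri relationship in the naphthalene: the ring oxygen sits on C8 and the spiro carbon on C1, so a hydroxyl on the spiro carbon can reach C8–H and close the five-membered naphtho[1,8-bc]furan ring (O, spiro C, C1, C8a, C8).
- Target 13 comes from the O-benzyl, O-silyl spiro N,O-ketal 11 by desilylation and then neutral debenzylation.
- 11 comes from the racemic hydroxylactam 10 by forming the O–C8 bond through hydroxyl-directed C–H activation; this closes the furan ring last and fixes the spiro centre by dynamic kinetic resolution.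
- 10 comes from the keto amide 9, made by oxidation of carbinol 8; 8 is the adduct of the C2-lithiated benzamide 6 with 2-benzyloxy-6-methyl-1-naphthaldehyde 3.
- Ring order: naphthalene and ring A are purchased, the lactam ring closes in step 5, the furan ring in step 6.

Key step: step 6

Assumption: the sense of induction of the amino acid ligand cannot be predicted with confidence, so Boc-tert-leucine is to be used as the enantiomer that proves to deliver the (R) spiro centre.

**Step 1**
Reactants: 1 6-methylnaphthalen-2-ol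
Product: 2 2-hydroxy-6-methylnaphthalene-1-carbaldehyde
Conditions: MgCl2, Et3N, paraformaldehyde, MeCN, reflux; then 1 M HCl
Reagents that add atoms: paraformaldehyde, as formaldehyde C=O
Why: Magnesium phenoxide-directed ortho-formylation (Casnati–Skattebøl reaction) should deliver formaldehyde to C1, the more nucleophilic alpha position of a 2-naphthol, with the hydroxymethyl stage oxidized in the flask by hydride transfer to a second formaldehyde.

**Step 2**
Reactants: 2 2-hydroxy-6-methylnaphthalene-1-carbaldehyde
Product: 3 2-(benzyloxy)-6-methylnaphthalene-1-carbaldehyde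
Conditions: BnBr, K2CO3, DMF, rt to 50 °C
Reagents that add atoms: benzyl bromide, BrCc1ccccc1
Why: Williamson ether synthesis on the phenoxide should give the benzyl ether, which masks the C2 oxygen against the aryllithium, the periodinane and PhI(OAc)2 used later.

**Step 3**
Reactants: 4 3-methoxybenzoyl chloride; 5 2-[(tert-butyldimethylsilyl)oxy]ethan-1-amine
Product: 6 N-{2-[(tert-butyldimethylsilyl)oxy]ethyl}-3-methoxybenzamide
Conditions: Et3N, CH2Cl2, 0 °C to rt
Reagents that add atoms: none
Why: N-acylation of the primary amine by the acid chloride (Schotten–Baumann type) should be clean, and the silyl ether is stable to Et3N.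

**Step 4**
Reactants: 6 N-{2-[(tert-butyldimethylsilyl)oxy]ethyl}-3-methoxybenzamide; 3 2-(benzyloxy)-6-methylnaphthalene-1-carbaldehyde
Product: 8 racemic 2-{[2-(benzyloxy)-6-methylnaphthalen-1-yl](hydroxy)methyl}-N-{2-[(tert-butyldimethylsilyl)oxy]ethyl}-3-methoxybenzamide, via dilithiated amide 7 (not isolated)
Conditions: s-BuLi (2.1 equiv), TMEDA, THF, −78 °C; then 3, −78 to −20 °C; sat. NH4Cl
Reagents that add atoms: none
Why: Directed ortho metalation should place lithium at C2, where the lithium amidate and the methoxy group direct cooperatively, and 1,2-addition of this aryllithium to the aldehyde forms the aryl–carbinol bond; the carbinol centre forms as a racemate and is erased in step 5.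

**Step 5**
Reactants: 8 racemic 2-{[2-(benzyloxy)-6-methylnaphthalen-1-yl](hydroxy)methyl}-N-{2-[(tert-butyldimethylsilyl)oxy]ethyl}-3-methoxybenzamide
Product: 10 racemic 3-[2-(benzyloxy)-6-methylnaphthalen-1-yl]-2-{2-[(tert-butyldimethylsilyl)oxy]ethyl}-3-hydroxy-4-methoxyisoindolin-1-one, via keto amide 9 (not isolated)
Conditions: Dess–Martin periodinane, NaHCO3, CH2Cl2, 0 °C to rt
Reagents that add atoms: none
Why: Dess–Martin oxidation of the doubly benzylic secondary alcohol should give the 2-aroylbenzamide, whose amide N–H adds to the ketone (ring–chain tautomerism, 5-exo-trig) to give the racemic five-membered hydroxylactam.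

**Step 6**
Reactants: 10 racemic 3-[2-(benzyloxy)-6-methylnaphthalen-1-yl]-2-{2-[(tert-butyldimethylsilyl)oxy]ethyl}-3-hydroxy-4-methoxyisoindolin-1-one
Product: 11 (R)-3'-(benzyloxy)-2-{2-[(tert-butyldimethylsilyl)oxy]ethyl}-7-methoxy-7'-methylspiro[isoindoline-1,2'-naphtho[1,8-bc]furan]-3-one
Conditions: Pd(OAc)2 (10 mol %), Boc-tert-leucine (30 mol %, enantiomer chosen for (R)-11), PhI(OAc)2 (1.5 equiv), Li2CO3 (1.5 equiv), C6F6, 80 °C
Reagents that add atoms: none
Why: Proposed new method: the hemiaminal oxygen of 10 binds divalent palladium as an alkoxide, concerted metalation–deprotonation assisted by the amino acid ligand cleaves the peri C8–H bond to give a six-membered palladacycle (Pd, O, spiro C, C1, C8a, C8), and PhI(OAc)2 oxidizes this to tetravalent palladium, from which C–O reductive elimination forms the O–C8 bond. The closest known reaction type is the hydroxyl-directed Pd(OAc)2/PhI(OAc)2 C–H activation with C–O cyclization of tertiary alcohols to dihydrobenzofurans, together with the use of Boc-amino acid ligands for enantioselective C–O forming C–H activation by the same redox couple; new here are the peri position and the dynamic resolution. The five-membered furan ring (O, spiro C, C1, C8a, C8) closes by reductive elimination with extrusion of palladium from the six-membered palladacycle, formally a 5-exo attack of the alkoxide oxygen on the peri aryl carbon. The spiro centre is selected and not created: the enantiomers of 10 interconvert through the achiral keto amide 9 under the carbonate base, and the chiral ligand on palladium should make C–H cleavage faster for one of them, so the ligand antipode controls the configuration. Site selectivity is secured by the substrate, since naphthalene C2 carries the benzyloxy group, the only ortho position of ring A next to the carbinol carbon carries the methoxy group, and only C8–H lies within reach of the bound oxygen. Chemoselectivity relies on both the phenol and the primary alcohol being masked as ethers, so that no other oxidizable or coordinating hydroxyl is present.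

**Step 7**
Reactants: 11 (R)-3'-(benzyloxy)-2-{2-[(tert-butyldimethylsilyl)oxy]ethyl}-7-methoxy-7'-methylspiro[isoindoline-1,2'-naphtho[1,8-bc]furan]-3-one
Product: 12 (R)-3'-(benzyloxy)-2-(2-hydroxyethyl)-7-methoxy-7'-methylspiro[isoindoline-1,2'-naphtho[1,8-bc]furan]-3-one
Conditions: Bu4NF (TBAF), AcOH (1:1), THF, 0 °C to rt
Reagents that add atoms: none
Why: Fluoride-mediated desilylation of the primary silyl ether, buffered with AcOH to stay near neutral, should leave the N,O-ketal and its stereocentre untouched.

**Step 8**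
Reactants: 12 (R)-3'-(benzyloxy)-2-(2-hydroxyethyl)-7-methoxy-7'-methylspiro[isoindoline-1,2'-naphtho[1,8-bc]furan]-3-one
Product: 13 (R)-3'-hydroxy-2-(2-hydroxyethyl)-7-methoxy-7'-methylspiro[isoindoline-1,2'-naphtho[1,8-bc]furan]-3-one
Conditions: H2 (1 atm), Pd/C (10 wt % palladium on carbon), EtOAc, rt, stopped at full conversion
Reagents that add atoms: none
Why: Catalytic hydrogenolysis should cleave the accessible primary benzyl aryl ether much faster than the shielded quaternary spiro C–O bond, and the neutral medium preserves the (R) centre.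

**Compound list**

1 | 6-methylnaphthalen-2-ol | Cc1ccc2cc(O)ccc2c1 | starting material
2 | 2-hydroxy-6-methylnaphthalene-1-carbaldehyde | Cc1ccc2c(C=O)c(O)ccc2c1 | intermediate
3 | 2-(benzyloxy)-6-methylnaphthalene-1-carbaldehyde | Cc1ccc2c(C=O)c(OCc3ccccc3)ccc2c1 | intermediate
4 | 3-methoxybenzoyl chloride | COc1cccc(C(=O)Cl)c1 | starting material
5 | 2-[(tert-butyldimethylsilyl)oxy]ethan-1-amine | NCCO[Si](C)(C)C(C)(C)C | starting material
6 | N-{2-[(tert-butyldimethylsilyl)oxy]ethyl}-3-methoxybenzamide | COc1cccc(C(=O)NCCO[Si](C)(C)C(C)(C)C)c1 | intermediate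
7 | N,2-dilithio derivative of 6 (lithium amidate, aryllithium at C2 between amide and methoxy) | [Li]c1c(OC)cccc1C(=O)N([Li])CCO[Si](C)(C)C(C)(C)C | intermediate (not isolated)
8 | racemic 2-{[2-(benzyloxy)-6-methylnaphthalen-1-yl](hydroxy)methyl}-N-{2-[(tert-butyldimethylsilyl)oxy]ethyl}-3-methoxybenzamide | COc1cccc(C(=O)NCCO[Si](C)(C)C(C)(C)C)c1C(O)c1c(OCc2ccccc2)ccc2cc(C)ccc12 | intermediate
9 | 2-[2-(benzyloxy)-6-methyl-1-naphthoyl]-N-{2-[(tert-butyldimethylsilyl)oxy]ethyl}-3-methoxybenzamide (keto amide) | COc1cccc(C(=O)NCCO[Si](C)(C)C(C)(C)C)c1C(=O)c1c(OCc2ccccc2)ccc2cc(C)ccc12 | intermediate (not isolated)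
10 | racemic 3-[2-(benzyloxy)-6-methylnaphthalen-1-yl]-2-{2-[(tert-butyldimethylsilyl)oxy]ethyl}-3-hydroxy-4-methoxyisoindolin-1-one | COc1cccc2c1C(O)(c1c(OCc3ccccc3)ccc3cc(C)ccc13)N(CCO[Si](C)(C)C(C)(C)C)C2=O | intermediate
11 | (R)-3'-(benzyloxy)-2-{2-[(tert-butyldimethylsilyl)oxy]ethyl}-7-methoxy-7'-methylspiro[isoindoline-1,2'-naphtho[1,8-bc]furan]-3-one | COc1cccc2c1[C@@]1(Oc3cc(C)cc4ccc(OCc5ccccc5)c1c34)N(CCO[Si](C)(C)C(C)(C)C)C2=O | intermediate
12 | (R)-3'-(benzyloxy)-2-(2-hydroxyethyl)-7-methoxy-7'-methylspiro[isoindoline-1,2'-naphtho[1,8-bc]furan]-3-one | COc1cccc2c1[C@@]1(Oc3cc(C)cc4ccc(OCc5ccccc5)c1c34)N(CCO)C2=O | intermediate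
13 | (R)-3'-hydroxy-2-(2-hydroxyethyl)-7-methoxy-7'-methylspiro[isoindoline-1,2'-naphtho[1,8-bc]furan]-3-one | COc1cccc2c1[C@@]1(Oc3cc(C)cc4ccc(O)c1c34)N(CCO)C2=O | target

**Step count**

Total steps: 8. Longest linear sequence: 7 (steps 1, 2, 4, 5, 6, 7, 8 from compound 1).

**Steps most likely to fail**

1. Step 6. Metalation at the peri position, which leads to a strained ring, may be slower than oxidative degradation by PhI(OAc)2 (benzylic oxidation, acetoxylation of the electron-rich naphthalene, amide-directed functionalization of ring A in the open keto amide form). The ligand may also fail to discriminate between the equilibrating enantiomers, or the product may lose configuration by reversible opening of the N,O-ketal. The fallback uses known chemistry, sets out from aldehyde 3 (with dianion 7 from amide 6) and comes back at 11. Carbonyl-directed peri bromination of 3 (Pd(OAc)2 catalyst, N-bromosuccinimide) should give 2-(benzyloxy)-8-bromo-6-methylnaphthalene-1-carbaldehyde F1. Pinnick oxidation (NaClO2, NaH2PO4, 2-methyl-2-butene) then gives 2-(benzyloxy)-8-bromo-6-methylnaphthalene-1-carboxylic acid F2. Copper-catalysed intramolecular Ullmann O-arylation of the carboxylate (CuI, Cs2CO3, DMF, heat) closes the peri lactone 3-(benzyloxy)-7-methylnaphtho[1,8-bc]furan-2-one F3, so the C8–O bond is made by a classical route. Addition of dianion 7 to the strained lactone carbonyl opens it to the peri-hydroxy keto amide F4. With catalytic pyridinium p-toluenesulfonate in CH2Cl2 over molecular sieves, F4 should lactamize and the resulting N-acyliminium ion be trapped by the peri naphthol, giving the racemic spiro N,O-ketal F5. Preparative chromatography on a chiral stationary phase then separates 11 from its (S)-enantiomer F6.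

2. Step 4. The aryllithium, flanked by the amidate and the methoxy group, may add only slowly to the aldehyde, which is crowded by the ortho benzyloxy group and the peri hydrogen. Proton transfer or metalation at the benzylic position of the benzyl ether could then compete, and the hydroxy amide may lactonize to a phthalide with loss of the side-chain amine during work-up. The fallback reverses the polarity of the bond construction, sets out from 6 and 1 and comes back at 10, bypassing 8 and 9. Dianion 7 is quenched with the small electrophile DMF to give 2-{2-[(tert-butyldimethylsilyl)oxy]ethyl}-3-hydroxy-4-methoxyisoindolin-1-one F7. Acid-catalysed aza-Friedel–Crafts amidoalkylation (catalytic diphenyl phosphate, CH2Cl2) of naphthol 1 at its nucleophilic C1 by the N-acyliminium ion from F7 gives 2-{2-[(tert-butyldimethylsilyl)oxy]ethyl}-3-(2-hydroxy-6-methylnaphthalen-1-yl)-4-methoxyisoindolin-1-one F8. O-Benzylation (BnBr, K2CO3, acetone) gives 3-[2-(benzyloxy)-6-methylnaphthalen-1-yl]-2-{2-[(tert-butyldimethylsilyl)oxy]ethyl}-4-methoxyisoindolin-1-one F9. Base-mediated aerobic hydroxylation of the acidic C3–H (Cs2CO3, O2, P(OEt)3, DMSO) then gives 10.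

3. Step 8. Hydrogenolysis may not stop at the benzyl ether: the strained, doubly benzylic spiro C–O bond could be cleaved reductively, or the catalyst surface could open the N,O-ketal and erode the configuration. The fallback moves the hydrogenolysis to a stage where the strained ring does not yet exist, sets out from 10 and comes back at 13. Hydrogenolysis of 10 (H2, Pd/C, EtOAc) gives 2-{2-[(tert-butyldimethylsilyl)oxy]ethyl}-3-hydroxy-3-(2-hydroxy-6-methylnaphthalen-1-yl)-4-methoxyisoindolin-1-one F10. Silylation of the phenol (TBSCl, imidazole, DMF; the hindered tertiary hydroxyl should stay free) gives the bis-silyl hydroxylactam 3-{2-[(tert-butyldimethylsilyl)oxy]-6-methylnaphthalen-1-yl}-2-{2-[(tert-butyldimethylsilyl)oxy]ethyl}-3-hydroxy-4-methoxyisoindolin-1-one F11. The cyclization of step 6 applied to F11 gives 3'-[(tert-butyldimethylsilyl)oxy]-2-{2-[(tert-butyldimethylsilyl)oxy]ethyl}-7-methoxy-7'-methylspiro[isoindoline-1,2'-naphtho[1,8-bc]furan]-3-one F12, which has the same spatial arrangement as 11 but the formal descriptor S, because silicon raises the priority of the naphthyl branch. One treatment with Bu4NF/AcOH removes both silyl groups and gives 13 without exposing the spiro compound to hydrogen; this costs one extra step.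

**Further compounds**

F1 | step 6 | 2-(benzyloxy)-8-bromo-6-methylnaphthalene-1-carbaldehyde | O=Cc1c(OCc2ccccc2)ccc2cc(C)cc(Br)c12
F2 | step 6 | 2-(benzyloxy)-8-bromo-6-methylnaphthalene-1-carboxylic acid | OC(=O)c1c(OCc2ccccc2)ccc2cc(C)cc(Br)c12
F3 | step 6 | 3-(benzyloxy)-7-methylnaphtho[1,8-bc]furan-2-one | O=C1Oc2cc(C)cc3ccc(OCc4ccccc4)c1c23
F4 | step 6 | 2-[2-(benzyloxy)-8-hydroxy-6-methyl-1-naphthoyl]-N-{2-[(tert-butyldimethylsilyl)oxy]ethyl}-3-methoxybenzamide | COc1cccc(C(=O)NCCO[Si](C)(C)C(C)(C)C)c1C(=O)c1c(OCc2ccccc2)ccc2cc(C)cc(O)c12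
F5 | step 6 | racemic 3'-(benzyloxy)-2-{2-[(tert-butyldimethylsilyl)oxy]ethyl}-7-methoxy-7'-methylspiro[isoindoline-1,2'-naphtho[1,8-bc]furan]-3-one | COc1cccc2c1C1(Oc3cc(C)cc4ccc(OCc5ccccc5)c1c34)N(CCO[Si](C)(C)C(C)(C)C)C2=O
F6 | step 6 | (S)-3'-(benzyloxy)-2-{2-[(tert-butyldimethylsilyl)oxy]ethyl}-7-methoxy-7'-methylspiro[isoindoline-1,2'-naphtho[1,8-bc]furan]-3-one | COc1cccc2c1[C@]1(Oc3cc(C)cc4ccc(OCc5ccccc5)c1c34)N(CCO[Si](C)(C)C(C)(C)C)C2=O
F7 | step 4 | 2-{2-[(tert-butyldimethylsilyl)oxy]ethyl}-3-hydroxy-4-methoxyisoindolin-1-one | COc1cccc2c1C(O)N(CCO[Si](C)(C)C(C)(C)C)C2=O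
F8 | step 4 | 2-{2-[(tert-butyldimethylsilyl)oxy]ethyl}-3-(2-hydroxy-6-methylnaphthalen-1-yl)-4-methoxyisoindolin-1-one | COc1cccc2c1C(c1c(O)ccc3cc(C)ccc13)N(CCO[Si](C)(C)C(C)(C)C)C2=O
F9 | step 4 | 3-[2-(benzyloxy)-6-methylnaphthalen-1-yl]-2-{2-[(tert-butyldimethylsilyl)oxy]ethyl}-4-methoxyisoindolin-1-one | COc1cccc2c1C(c1c(OCc3ccccc3)ccc3cc(C)ccc13)N(CCO[Si](C)(C)C(C)(C)C)C2=O
F10 | step 8 | 2-{2-[(tert-butyldimethylsilyl)oxy]ethyl}-3-hydroxy-3-(2-hydroxy-6-methylnaphthalen-1-yl)-4-methoxyisoindolin-1-one | COc1cccc2c1C(O)(c1c(O)ccc3cc(C)ccc13)N(CCO[Si](C)(C)C(C)(C)C)C2=O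
F11 | step 8 | 3-{2-[(tert-butyldimethylsilyl)oxy]-6-methylnaphthalen-1-yl}-2-{2-[(tert-butyldimethylsilyl)oxy]ethyl}-3-hydroxy-4-methoxyisoindolin-1-one | COc1cccc2c1C(O)(c1c(O[Si](C)(C)C(C)(C)C)ccc3cc(C)ccc13)N(CCO[Si](C)(C)C(C)(C)C)C2=O
F12 | step 8 | 3'-[(tert-butyldimethylsilyl)oxy]-2-{2-[(tert-butyldimethylsilyl)oxy]ethyl}-7-methoxy-7'-methylspiro[isoindoline-1,2'-naphtho[1,8-bc]furan]-3-one, spatial arrangement as in 11 | COc1cccc2c1[C@@]1(Oc3cc(C)cc4ccc(O[Si](C)(C)C(C)(C)C)c1c34)N(CCO[Si](C)(C)C(C)(C)C)C2=O
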